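## Retrosynthetic overview

1. The strategy rests on the 1,4-diketone C4(=O)–C3–C3'–C4'(=O), which joins the pyranone ring of the 2,3-trans unit to that of the 2,3-cis unit. With (3R,3'S), H3 and H3' lie cis once C4 and C4' are brought together, so the diketone is the cleavage product of a cis-3,4-disubstituted cyclobutene C3–C4=C4'–C3'.
2. The cyclobutene is opened at C3–C3' (retro-4π) to the diene C3=C4–C4'=C3' of a C2-symmetric (2S,2'S)-4,4'-bi(2H-chromene). Excited-state disrotation places H3 and H3' cis, and two like-configured C2 centres then force one pyran ring to be 2,3-trans and the other 2,3-cis.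
3. In the cisoid rotamer needed for closure, C4a and C4a' are syn and the oxygens on C5 and C5' face each other. These two positions therefore share one o-xylylene bridge (O5–CH2–C6H4–CH2–O5') instead of two benzyl groups. The bridge excludes the transoid rotamer, makes the C4–C4' coupling intramolecular, and leaves in the final hydrogenolysis.
4. The diene comes from a bis(enol triflate) by borylative palladium coupling. The bis-flavanone comes from a twofold rhodium-catalysed asymmetric 1,4-addition of 4-methoxyphenylboronic acid to a xylylene-linked bis-chromone made from 5,7-dihydroxychromone.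
5. Ring order: benzopyranone rings (bought) → twelve-membered tether ring (step 5) → cyclobutene (step 6) → cyclobutene cleaved to the diketone (step 7) → bridge and benzyl groups removed (step 8).

Key step: step 6

Remark: chromane locants are used (O1, C2, C3, C4, C4a, C5–C8, C8a). Unprimed locants belong to the 2,3-trans unit and primed ones to the 2,3-cis unit. The target SMILES reads (2S,3R,2'S,3'S).

## Route

Step 1
Reactants: 1 5,7-dihydroxy-4H-chromen-4-one; 2 benzyl bromide
Product: 3 7-(benzyloxy)-5-hydroxy-4H-chromen-4-one
Conditions: BnBr (1.05 equiv), K2CO3 (1.1 equiv), acetone, reflux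
Reagents that add atoms: benzyl bromide, BrCc1ccccc1
Why: Williamson etherification, in which the 5-OH is held in a hydrogen bond to the C4 carbonyl and is much less acidic and nucleophilic than the 7-OH, so one equivalent of benzyl bromide should alkylate O7 only.

Step 2
Reactants: 3 7-(benzyloxy)-5-hydroxy-4H-chromen-4-one (2.1 equiv); 4 1,2-bis(bromomethyl)benzene
Product: 5 1,2-bis({[7-(benzyloxy)-4-oxo-4H-chromen-5-yl]oxy}methyl)benzene
Conditions: Cs2CO3, MeCN, 60 °C
Reagents that add atoms: 1,2-bis(bromomethyl)benzene, BrCc1ccccc1CBr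
Why: Twofold Williamson etherification in which the stronger, more soluble base breaks the chelate of the only free hydroxyl of 3, so each benzylic bromide of 4 can only end as an O5 ether, and the base is harmless because no stereocentre is present yet.

Step 3
Reactants: 5 xylylene-linked bis-chromone; 6 4-methoxyphenylboronic acid (4 equiv)
Product: 7 1,2-bis({[(2S)-7-(benzyloxy)-2-(4-methoxyphenyl)-4-oxochroman-5-yl]oxy}methyl)benzene
Conditions: [Rh(OH)(cod)]2 (2.5 mol %), (S)-MeO-F12-BIPHEP (5.5 mol %), toluene/H2O, 25 °C
Reagents that add atoms: 4-methoxyphenylboronic acid, COc1ccc(B(O)O)cc1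
Why: Hayashi–Miyaura rhodium-catalysed asymmetric 1,4-addition of an arylboronic acid to a chromone, a known base-free entry to enantioenriched flavanones that does not open the product; the ligand antipode that gives (S)-3-arylcyclohexanones from cyclohexenone shields the same face of C2=C3 here and sets (2S) and (2'S) independently, and a mismatched addition ends in the separable (2S,2'R) diastereomer, which should raise the enantiopurity of 7.

Step 4
Reactants: 7 xylylene-linked bis-flavanone
Product: 8 bis(enol triflate), 1,2-bis({[(2S)-7-(benzyloxy)-2-(4-methoxyphenyl)-4-(trifluoromethylsulfonyloxy)-2H-chromen-5-yl]oxy}methyl)benzene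
Conditions: Comins' reagent (2.6 equiv), then slow addition of KN(SiMe3)2 (2.4 equiv), THF, −78 °C
Reagents that add atoms: Comins' reagent, N-(5-chloropyridin-2-yl)bis(trifluoromethanesulfonimide), FC(F)(F)S(=O)(=O)N(c1ccc(Cl)cn1)S(=O)(=O)C(F)(F)F
Why: Kinetic enolate O-triflation at the only enolisable position, C3, where trapping in situ at −78 °C keeps the enolate lifetime too short for E1cB opening of the O1–C2 bond, so C2 and C2' should be retained.

Step 5
Reactants: 8 bis(enol triflate)
Product: 10 O5,O5'-xylylene-bridged (2S,2'S)-4,4'-bi(2H-chromene), via boronate triflate 9 (not isolated)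
Conditions: B2pin2 (1.05 equiv), PdCl2(dppf) (10 mol %), K3PO4 (4 equiv), dioxane/H2O, 2 mM, 50 °C
Reagents that add atoms: bis(pinacolato)diboron, CC1(C)OB(OC1(C)C)B1OC(C)(C)C(C)(C)O1 (its boryl group is carried only by 9)
Why: One-pot Miyaura borylation and intramolecular Suzuki–Miyaura coupling of alkenyl triflates, in which one C4–OTf becomes the pinacol boronate 9 and then couples with the remaining C4'–OTf under the same catalyst, the bridge turning a peri-hindered homocoupling into a twelve-membered ring closure at high dilution, with C2 and C2' untouched and either helical form about the new C4–C4' axis acceptable.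

Step 6
Reactants: 10 O5,O5'-xylylene-bridged (2S,2'S)-4,4'-bi(2H-chromene)
Product: 11 cis-fused cyclobutene (C3–C3' single bond, C4=C4' double bond; H3/H3' cis, H2/H3 trans, H2'/H3' cis)
Conditions: hν (340 nm UV-LED, long-wavelength edge of the diene band), degassed toluene (1 mM), −40 °C, FEP-tube flow reactor, O2 excluded
Reagents that add atoms: none
Why: Proposed new method: direct excitation of the cisoid diene C3=C4–C4'=C3' populates the singlet ππ* state, in which C4–C4' gains double-bond character and the termini C3 and C3' turn in the disrotatory sense allowed for a four-electron excited-state electrocyclisation, so the C3–C3' σ bond and the C4=C4' alkene form in one event. The closest known reaction type is the photocyclisation of 1,1'-bicycloalkenyls and of cisoid cyclic 1,3-dienes to cyclobutenes, which has not been shown on a 4,4'-bi(2H-chromene). The one new ring, the four-membered carbocycle C3–C4–C4'–C3', is closed by this 4π disrotatory mode and is cis-fused to both pyran rings. C3 and C3' are set by orbital symmetry, because H3 and H3' are the inward substituents of the diene and must end cis; the C2 axis of 10, kept in both of its helical forms, interchanges the two disrotatory senses, so only one isomer can arise, and the fixed (2S) and (2'S) centres make it trans in one pyran ring and cis in the other. The selectivity needed is chemoselectivity between two excited-state channels, since closure must be faster than the photochromic opening of C2–O1 to an o-quinone methide that would scramble C2; the bridge helps by holding every molecule on the cisoid side from which closure starts, and red-edge irradiation in the cold addresses the conjugated diene rather than an isolated chromene. Thermal reversion of 11 is blocked, because conrotatory opening would place a trans double bond in a six-membered ring.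

Step 7
Reactants: 11 cis-fused cyclobutene
Product: 13 (2S,3R,2'S,3'S)-xylylene-bridged 3,3'-bichroman-4,4'-dione, via secondary ozonide 12 (not isolated)
Conditions: O3 (1.0 equiv, titrated solution in CH2Cl2), CH2Cl2, −78 °C; then PPh3 (1.5 equiv), −78 °C → rt
Reagents that add atoms: ozone, [O-][O+]=O
Why: Criegee ozonolysis of a cyclobutene to a 1,4-diketone, in which the strained, tetrasubstituted, doubly donor-aryl-substituted C4=C4' bond is by far the most nucleophilic π bond and should consume the single equivalent of ozone before the arenes or benzylic C–H bonds react, while the neutral reductive work-up leaves C2, C3, C2' and C3' untouched.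

Step 8
Reactants: 13 xylylene-bridged 3,3'-bichroman-4,4'-dione
Product: 14 target, (2S,3R,2'S,3'S)-5,5',7,7'-tetrahydroxy-2,2'-bis(4-methoxyphenyl)-3,3'-bichroman-4,4'-dione
Conditions: H2 (1 atm), Pd/C (10 wt %), EtOAc/THF, rt, stopped after uptake of 4 equiv H2
Reagents that add atoms: none
Why: Heterogeneous hydrogenolysis of aryl benzyl ethers cleaves all four ArO–CH2Ar bonds (two benzyl groups and both ends of the bridge) under neutral conditions that neither enolise C3/C3' nor open the pyranone rings, the methyl ethers being inert and the hindered secondary C2–O1 bonds reacting more slowly.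

## Compound list

1 | 5,7-dihydroxy-4H-chromen-4-one | O=c1ccoc2cc(O)cc(O)c12 | starting material
2 | benzyl bromide | BrCc1ccccc1 | starting material
3 | 7-(benzyloxy)-5-hydroxy-4H-chromen-4-one | O=c1ccoc2cc(OCc3ccccc3)cc(O)c12 | intermediate
4 | 1,2-bis(bromomethyl)benzene | BrCc1ccccc1CBr | starting material
5 | 1,2-bis({[7-(benzyloxy)-4-oxo-4H-chromen-5-yl]oxy}methyl)benzene | O=c1ccoc2cc(OCc3ccccc3)cc(OCc3ccccc3COc3cc(OCc4ccccc4)cc4occc(=O)c34)c12 | intermediate
6 | 4-methoxyphenylboronic acid | COc1ccc(B(O)O)cc1 | starting material
7 | 1,2-bis({[(2S)-7-(benzyloxy)-2-(4-methoxyphenyl)-4-oxochroman-5-yl]oxy}methyl)benzene | COc1ccc([C@H]2Oc3cc(OCc4ccccc4)cc(OCc4ccccc4COc4cc(OCc5ccccc5)cc5O[C@H](c6ccc(OC)cc6)CC(=O)c45)c3C(=O)C2)cc1 | intermediate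
8 | 1,2-bis({[(2S)-7-(benzyloxy)-2-(4-methoxyphenyl)-4-(trifluoromethylsulfonyloxy)-2H-chromen-5-yl]oxy}methyl)benzene | COc1ccc([C@H]2Oc3cc(OCc4ccccc4)cc(OCc4ccccc4COc4cc(OCc5ccccc5)cc5O[C@H](c6ccc(OC)cc6)C=C(OS(=O)(=O)C(F)(F)F)c45)c3C(OS(=O)(=O)C(F)(F)F)=C2)cc1 | intermediate
9 | boronate triflate: as 8, with one C4–OTf replaced by C4–B(pin) | COc1ccc([C@H]2Oc3cc(OCc4ccccc4)cc(OCc4ccccc4COc4cc(OCc5ccccc5)cc5O[C@H](c6ccc(OC)cc6)C=C(OS(=O)(=O)C(F)(F)F)c45)c3C(B3OC(C)(C)C(C)(C)O3)=C2)cc1 | intermediate (not isolated)
10 | (2S,2'S)-7,7'-bis(benzyloxy)-2,2'-bis(4-methoxyphenyl)-5,5'-[1,2-phenylenebis(methyleneoxy)]-4,4'-bi(2H-chromene), C2-symmetric, twelve-membered tether ring, either helical form about C4–C4' | COc1ccc([C@H]2Oc3cc(OCc4ccccc4)cc4OCc5ccccc5COc5cc(OCc6ccccc6)cc6O[C@H](c7ccc(OC)cc7)C=C(C(=C2)c34)c56)cc1 | intermediate (key-step precursor)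
11 | cyclobutene C3–C4=C4'–C3' cis-fused to both pyran rings of the bridged dimer; H3/H3' cis, H2/H3 trans, H2'/H3' cis; (2S,3S,2'S,3'R) by the CIP rules for this skeleton | COc1ccc([C@H]2Oc3cc(OCc4ccccc4)cc4OCc5ccccc5COc5cc(OCc6ccccc6)cc6O[C@H](c7ccc(OC)cc7)[C@@H]7[C@H]2C(c34)=C7c56)cc1 | intermediate (key-step product)
12 | secondary ozonide: 2,3,7-trioxabicyclo[2.2.1]heptane with C4 and C4' as bridgeheads and C3–C3' as the carbon bridge, C2 and C2' exo | COc1ccc([C@H]2Oc3cc(OCc4ccccc4)cc4OCc5ccccc5COc5cc(OCc6ccccc6)cc6O[C@H](c7ccc(OC)cc7)[C@@H]7[C@H]2[C@@]8(c34)OO[C@@]7(O8)c56)cc1 | intermediate (not isolated)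
13 | (2S,3R,2'S,3'S)-7,7'-bis(benzyloxy)-2,2'-bis(4-methoxyphenyl)-5,5'-[1,2-phenylenebis(methyleneoxy)]-3,3'-bichroman-4,4'-dione | COc1ccc([C@H]2Oc3cc(OCc4ccccc4)cc4OCc5ccccc5COc5cc(OCc6ccccc6)cc6O[C@H](c7ccc(OC)cc7)[C@@H](C(=O)c56)[C@H]2C(=O)c34)cc1 | intermediate
14 | (2S,3R,2'S,3'S)-5,5',7,7'-tetrahydroxy-2,2'-bis(4-methoxyphenyl)-3,3'-bichroman-4,4'-dione (CNP0260837.2) | COc1ccc([C@H]2Oc3cc(O)cc(O)c3C(=O)[C@@H]2[C@@H]2C(=O)c3c(O)cc(O)cc3O[C@@H]2c2ccc(OC)cc2)cc1 | target

Total step count: 8
Longest linear sequence: 8 steps (1 → 14)

## Steps most likely to fail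

**Step 6.** Excited-state opening of the C2–O1 bond may run faster than closure and scramble C2 and C2'. Alternatively, the excited diene may decay without bond formation, because the O5/O5' contact resists flattening about C4–C4'.

The fallback uses known chemistry and makes C3–C3' by oxidative enolate coupling instead of electrocyclisation. It sets out from 7 and returns at 13, bypassing steps 4 to 7.
- 7 is doubly deprotonated (LiN(SiMe3)2, THF, −78 °C) to the dilithium bis-enolate F1.
- F1 is oxidised with CuCl2 (DMF/THF, −78 → 0 °C) in an intramolecular oxidative enolate coupling. Each enolate should bond on the face away from its own C2 aryl group, giving the C2-symmetric trans,trans diketone F2.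
- One equivalent of LiN(SiMe3)2 at −78 °C removes H3 of either equivalent unit to give the mono-enolate F3. In F3 the neighbouring aryl group sits pseudo-axial to avoid allylic strain.
- Kinetic protonation (AcOH in THF, −78 °C) from the open face places the new hydrogen anti to that aryl group. This is the 2',3'-cis arrangement of 13.

**Step 7.** Ozone may over-oxidise the four electron-rich arenes or the benzylic ethers, or an aryl group may migrate in the peroxidic intermediate.

The fallback replaces the one-step cleavage with two chemoselective steps. It sets out from 11 and returns at 13.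
- Dihydroxylation (OsO4 cat., NMO, MeSO2NH2, acetone/H2O) can only occur on the face bearing H3 and H3', because the other face would give trans-fused rings. It should give the cis-4,4'-diol F4.
- Glycol cleavage with Pb(OAc)4 (CH2Cl2, 0 °C) then gives 13.

**Step 5.** Oligomerisation or protodeborylation may compete with ring closure. Reversible ionisation of the allylic C2–O1 bond by zerovalent palladium may also erode C2.

The fallback is free of palladium and enolates. It sets out from 7 and returns at 10, also bypassing step 4.
- Intramolecular ketyl coupling (SmI2, HMPA, THF, high dilution) should give the 4,4'-pinacol F5 as a mixture at the two carbinol centres, which are lost in the next step.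
- Twofold syn-dehydration towards C3 and C3' with Burgess reagent (toluene, 50 °C) follows the classical pinacol–dehydration route to 1,1'-bicycloalkenyls and gives 10.

## Further compounds

F1 | step 6 | dilithium bis-enolate of 7 | COc1ccc([C@H]2Oc3cc(OCc4ccccc4)cc(OCc4ccccc4COc4cc(OCc5ccccc5)cc5O[C@H](c6ccc(OC)cc6)C=C([O-])c45)c3C([O-])=C2)cc1.[Li+].[Li+]
F2 | step 6 | (2S,3R,2'S,3'R)-7,7'-bis(benzyloxy)-2,2'-bis(4-methoxyphenyl)-5,5'-[1,2-phenylenebis(methyleneoxy)]-3,3'-bichroman-4,4'-dione (trans,trans) | COc1ccc([C@H]2Oc3cc(OCc4ccccc4)cc4OCc5ccccc5COc5cc(OCc6ccccc6)cc6O[C@H](c7ccc(OC)cc7)[C@H](C(=O)c56)[C@H]2C(=O)c34)cc1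
F3 | step 6 | mono-lithium C3'=C4' enolate of F2 | COc1ccc([C@H]2Oc3cc(OCc4ccccc4)cc4OCc5ccccc5COc5cc(OCc6ccccc6)cc6O[C@H](c7ccc(OC)cc7)C(=C([O-])c56)[C@H]2C(=O)c34)cc1.[Li+]
F4 | step 7 | cis-4,4'-diol of 11, hydroxyl groups on the face of H3 and H3' | COc1ccc([C@H]2Oc3cc(OCc4ccccc4)cc4OCc5ccccc5COc5cc(OCc6ccccc6)cc6O[C@H](c7ccc(OC)cc7)[C@@H]7[C@H]2[C@](O)(c34)[C@]7(O)c56)cc1
F5 | step 5 | (2S,2'S)-xylylene-bridged 4,4'-bichroman-4,4'-diol (pinacol, mixture at C4 and C4') | COc1ccc([C@H]2Oc3cc(OCc4ccccc4)cc4OCc5ccccc5COc5cc(OCc6ccccc6)cc6O[C@H](c7ccc(OC)cc7)CC(O)(C(O)(C2)c34)c56)cc1
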